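## Retrosynthetic overview

1. Last operation: hydrogenolysis of two benzyl ethers frees the catechol; everything else, including C4 (R), is already in place.
2. Key disconnection: lactone ring B is opened at the acyl–oxygen bond O1–C2 (and, in the same catalytic event, at C4–C4a). This gives a 4-alkylresorcinol (ring A with the bibenzyl arm) and a benzyl-protected caffeoyl aldehyde. In the forward sense a chiral carbene/oxidant system first joins the two through an aryl ester C–O bond, then relays that ester into the lactone while fixing C4.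
3. The resorcinol partner comes from resorcinol and (3,4-dimethoxyphenyl)acetic acid by C-acylation and carbonyl-to-methylene reduction.
4. The enal comes from 3,4-bis(benzyloxy)benzaldehyde by a two-carbon Wittig homologation.
5. Ring order: the three benzene rings are bought; ring B (the lactone) is the only ring made, in step 4.

Assumption: C4 of the target is R (CIP analysis of the given SMILES), and the new annulation is taken to follow the usual face-shielding model of the aminoindanol carbene family; if the opposite sense were found, the mirror-image (5aS,10bR) salt would be used, nothing else changing.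

## Route

Step 1
Reactants: 1 resorcinol; 2 (3,4-dimethoxyphenyl)acetic acid
Product: 3 1-(2,4-dihydroxyphenyl)-2-(3,4-dimethoxyphenyl)ethan-1-one
Conditions: BF3·OEt2 (neat, as solvent), 85 °C, 2 h; then aq NaOAc
Reagents that add atoms: none
Why: Friedel–Crafts (Nencki-type) C-acylation of resorcinol by the BF3-activated arylacetic acid occurs at C4 (para to one OH, ortho to the other), the standard deoxybenzoin synthesis; no stereocentre is formed.

Step 2
Reactants: 3 1-(2,4-dihydroxyphenyl)-2-(3,4-dimethoxyphenyl)ethan-1-one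
Product: 4 4-[2-(3,4-dimethoxyphenyl)ethyl]benzene-1,3-diol
Conditions: Et3SiH (3 equiv), CF3CO2H, 25 → 50 °C
Reagents that add atoms: none
Why: Ionic hydrogenation: the protonated ketone and then the benzylic cation, both stabilised by the ortho and para OH groups, each take hydride from the silane, giving the methylene compound; no stereocentre is formed.

Step 3
Reactants: 5 3,4-bis(benzyloxy)benzaldehyde; 6 (triphenylphosphoranylidene)acetaldehyde
Product: 7 (2E)-3-[3,4-bis(benzyloxy)phenyl]prop-2-enal
Conditions: 6 (1.1 equiv), toluene, 90 °C, 16 h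
Reagents that add atoms: none
Why: Wittig reaction of the stabilised formylmethylene ylide with an aromatic aldehyde is E-selective, and a small excess of ylide limits a second homologation.

Step 4
Reactants: 4 4-[2-(3,4-dimethoxyphenyl)ethyl]benzene-1,3-diol; 7 (2E)-3-[3,4-bis(benzyloxy)phenyl]prop-2-enal
Product: 10 (4R)-4-[3,4-bis(benzyloxy)phenyl]-6-[2-(3,4-dimethoxyphenyl)ethyl]-7-hydroxy-3,4-dihydro-2H-chromen-2-one, via acyl azolium chloride 8 (not isolated), via aryl ester 9 (not isolated)
Conditions: 4 (1.2 equiv), 7 (1.0 equiv), (5aR,10bS)-2-mesityl-5a,10b-dihydro-4H,6H-indeno[2,1-b][1,2,4]triazolo[4,3-d][1,4]oxazin-2-ium chloride (10 mol %), 1,8-diazabicyclo[5.4.0]undec-7-ene (DBU, 0.3 equiv), 3,3',5,5'-tetra-tert-butyl-4,4'-diphenoquinone (1.2 equiv), 4 Å molecular sieves, toluene, 25 → 45 °C, argon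
Reagents that add atoms: none
Why: Proposed new method: the carbene and the diphenoquinone turn enal 7 into unsaturated acyl azolium 8, which O-acylates the less hindered phenoxide of 4 to give aryl ester 9 (C–O bond; reversible, because the carbene re-adds to 9 and regenerates the 8/phenoxide ion pair); in that ion pair the resorcinolate attacks C-β through its C6 (ortho to the acylated oxygen, para to the second OH; direct 1,4-addition or O-addition followed by a [3,3] shift) on the Re face left open by the indane wall of the catalyst, which sets C4 as R, and after rearomatisation the ortho phenol closes the lactone C–O bond O1–C2 and releases the carbene; closest known reaction type: oxidative carbene-catalysed annulation of enals with 1,3-dicarbonyl enols and naphthols through unsaturated acyl azolium ions (Coates–Claisen-type annulation) and the carbene-catalysed rearrangement of unsaturated enol esters to dihydropyranones, neither shown for a simple unsymmetrical 4-alkylresorcinol carrying a second free OH.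

Step 5
Reactants: 10 (4R)-4-[3,4-bis(benzyloxy)phenyl]-6-[2-(3,4-dimethoxyphenyl)ethyl]-7-hydroxy-3,4-dihydro-2H-chromen-2-one
Product: 11 (4R)-4-(3,4-dihydroxyphenyl)-6-[2-(3,4-dimethoxyphenyl)ethyl]-7-hydroxy-3,4-dihydro-2H-chromen-2-one (CNP0376539.1)
Conditions: H2 (1 atm), Pd/C (10 wt % Pd, 10 mol %), EtOAc–THF 1:1, 25 °C
Reagents that add atoms: none
Why: Catalytic hydrogenolysis of the two benzyl aryl ethers is neutral and non-nucleophilic, so the aryl lactone, the methyl ethers and the C4 stereocentre (no acidic hydrogen or leaving group there) are untouched.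

## Compound list

1 | resorcinol (benzene-1,3-diol) | Oc1cccc(O)c1 | starting material
2 | (3,4-dimethoxyphenyl)acetic acid | COc1ccc(CC(=O)O)cc1OC | starting material
3 | 1-(2,4-dihydroxyphenyl)-2-(3,4-dimethoxyphenyl)ethan-1-one | COc1ccc(CC(=O)c2ccc(O)cc2O)cc1OC | intermediate
4 | 4-[2-(3,4-dimethoxyphenyl)ethyl]benzene-1,3-diol | COc1ccc(CCc2ccc(O)cc2O)cc1OC | intermediate
5 | 3,4-bis(benzyloxy)benzaldehyde | O=Cc1ccc(OCc2ccccc2)c(OCc2ccccc2)c1 | starting material
6 | (triphenylphosphoranylidene)acetaldehyde | O=CC=P(c1ccccc1)(c1ccccc1)c1ccccc1 | starting material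
7 | (2E)-3-[3,4-bis(benzyloxy)phenyl]prop-2-enal | O=C/C=C/c1ccc(OCc2ccccc2)c(OCc2ccccc2)c1 | intermediate
8 | (5aR,10bS)-1-{(2E)-3-[3,4-bis(benzyloxy)phenyl]prop-2-enoyl}-2-mesityl-5a,10b-dihydro-4H,6H-indeno[2,1-b][1,2,4]triazolo[4,3-d][1,4]oxazin-2-ium chloride (acyl azolium chloride) | O=C(/C=C/c1ccc(OCc2ccccc2)c(OCc2ccccc2)c1)c1n2c(n[n+]1-c1c(C)cc(C)cc1C)CO[C@@H]1Cc3ccccc3[C@@H]12.[Cl-] | intermediate
9 | 4-[2-(3,4-dimethoxyphenyl)ethyl]-3-hydroxyphenyl (2E)-3-[3,4-bis(benzyloxy)phenyl]prop-2-enoate (aryl ester) | COc1ccc(CCc2ccc(OC(=O)/C=C/c3ccc(OCc4ccccc4)c(OCc4ccccc4)c3)cc2O)cc1OC | intermediate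
10 | (4R)-4-[3,4-bis(benzyloxy)phenyl]-6-[2-(3,4-dimethoxyphenyl)ethyl]-7-hydroxy-3,4-dihydro-2H-chromen-2-one | COc1ccc(CCc2cc3c(cc2O)OC(=O)C[C@@H]3c2ccc(OCc4ccccc4)c(OCc4ccccc4)c2)cc1OC | intermediate
11 | (4R)-4-(3,4-dihydroxyphenyl)-6-[2-(3,4-dimethoxyphenyl)ethyl]-7-hydroxy-3,4-dihydro-2H-chromen-2-one | COc1ccc(CCc2cc3c(cc2O)OC(=O)C[C@@H]3c2ccc(O)c(O)c2)cc1OC | target

## Step count and risks

Total steps: 5. Longest linear sequence: 4 steps (steps 1, 2, 4, 5; 1 → 3 → 4 → 10 → 11).

The three steps most likely to fail: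

- **Step 4 (the proposed annulation).** Risks: the reaction may rest at aryl ester 9 if the carbene does not re-activate it; the resorcinol may attack through C2 instead of C6; the ee may be modest; and the enal may divert into redox esterification. Fallback, known chemistry, setting out from 4 and 7: an iminium-catalysed Friedel–Crafts alkylation/hemiacetalisation with (R)-2-[diphenyl(trimethylsilyloxy)methyl]pyrrolidine (20 mol %) and benzoic acid (20 mol %) in CH2Cl2 at 0 °C. The amine's bulky group blocks the Si face of the E-iminium ion, so the resorcinol C6 adds to the Re face and the ortho OH closes onto the aldehyde. This gives (4R)-4-[3,4-bis(benzyloxy)phenyl]-6-[2-(3,4-dimethoxyphenyl)ethyl]-3,4-dihydro-2H-chromene-2,7-diol F1 as a mixture of C2 anomers. Lactol oxidation with pyridinium chlorochromate, [C5H5NH][CrO3Cl], buffered with NaOAc in CH2Cl2, then comes back to the route at 10.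

- **Step 2 (ionic hydrogenation).** Risk: the hydrogen-bonded, vinylogous-acid ketone may reduce slowly or give benzylic dimers. Fallback setting out from 3: NaBH4 in EtOH–THF gives 4-[2-(3,4-dimethoxyphenyl)-1-hydroxyethyl]benzene-1,3-diol F2. This is dehydrated with catalytic p-toluenesulfonic acid in toluene at 80 °C to 4-[(E)-2-(3,4-dimethoxyphenyl)ethenyl]benzene-1,3-diol F3. Hydrogenation of the alkene (H2, Pd/C, EtOAc) comes back to the route at 4.

- **Step 3 (Wittig homologation).** Risk: the electron-rich aldehyde reacts sluggishly and the product enal can be homologated a second time. Fallback setting out from 5: Horner–Wadsworth–Emmons olefination with triethyl phosphonoacetate and NaH in THF gives ethyl (2E)-3-[3,4-bis(benzyloxy)phenyl]prop-2-enoate F4. Reduction with i-Bu2AlH in CH2Cl2 at −78 °C gives (2E)-3-[3,4-bis(benzyloxy)phenyl]prop-2-en-1-ol F5. Allylic oxidation with MnO2 in CH2Cl2 comes back to the route at 7.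

## Further compounds

F1 | step 4 | (4R)-4-[3,4-bis(benzyloxy)phenyl]-6-[2-(3,4-dimethoxyphenyl)ethyl]-3,4-dihydro-2H-chromene-2,7-diol (C2 anomer mixture) | COc1ccc(CCc2cc3c(cc2O)OC(O)C[C@@H]3c2ccc(OCc4ccccc4)c(OCc4ccccc4)c2)cc1OC
F2 | step 2 | 4-[2-(3,4-dimethoxyphenyl)-1-hydroxyethyl]benzene-1,3-diol (racemic) | COc1ccc(CC(O)c2ccc(O)cc2O)cc1OC
F3 | step 2 | 4-[(E)-2-(3,4-dimethoxyphenyl)ethenyl]benzene-1,3-diol | COc1ccc(/C=C/c2ccc(O)cc2O)cc1OC
F4 | step 3 | ethyl (2E)-3-[3,4-bis(benzyloxy)phenyl]prop-2-enoate | CCOC(=O)/C=C/c1ccc(OCc2ccccc2)c(OCc2ccccc2)c1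
F5 | step 3 | (2E)-3-[3,4-bis(benzyloxy)phenyl]prop-2-en-1-ol | OC/C=C/c1ccc(OCc2ccccc2)c(OCc2ccccc2)c1
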